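## Retrosynthetic overview
1. The prenyl terminus and the acetate come last. The target derives from an (8S)-homoallylic alcohol by O-acetylation and cross-metathesis with 2-methylbut-2-ene.
2. Key disconnection C8–C9: reagent-controlled allylboration of a ring-bearing 2-substituted acrolein (fragment 1, which already carries both angelates and the epoxide) with B-allyldiisopinocampheylborane (fragment 2).
3. The enal comes from allylic oxidation of the isopropenyl CH3 of the bis-angelate epoxide. That compound comes from the all-cis epoxy diol and angelic acid.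
4. The epoxy diol comes from OH-directed epoxidation of the all-cis cyclohexenediol. The diol is reached by Luche reduction (C2), Mitsunobu inversion (C1) and Rubottom oxidation of (R)-carvone (C6 from the chiral pool).
5. Rings: the six-membered ring is bought with carvone. The oxirane is the only ring made (step 6), and it is made before the side chain is grown.

**Convention.** Bisabolane locants of the target are used for all ring compounds.
- C1 and C2 are the ester carbinols, with C1 next to C6.
- C3 is the epoxide carbon bearing CH3, C4 is the epoxide CH, and C5 is CH2.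
- C6 is the ring CH bearing C7(=C14H2)–C8–C9–C10=C11.
- β is the ring face carrying the C6 side chain; α is the other face.

**Assumption.** The target is taken exactly as drawn, which decodes to (1R,2R,3S,4S,6S,8S). The side chain, both ring esters and the epoxide oxygen all lie on the β face, and both C5 esters are Z (angelates).

## Route

Step 1
Reactants: 1 (R)-(−)-carvone
Product: 3 carvone trimethylsilyl dienol ether, via lithium dienolate 2 (not isolated)
Conditions: LiN(iPr)2 (1.1 equiv), THF, −78 °C, 45 min; Me3SiCl (1.3 equiv), −78 → 0 °C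
Reagents that add atoms: chlorotrimethylsilane, C[Si](C)(C)Cl
Why: Kinetic α′-deprotonation of the cross-conjugated enone by a hindered lithium amide followed by O-silylation (silyl enol ether formation) leaves the carvone stereocentre (future C6) untouched.

Step 2
Reactants: 3 carvone trimethylsilyl dienol ether
Product: 5 trans-6-hydroxycarvone (1α-OH), via 6-trimethylsilyloxycarvone 4 (not isolated)
Conditions: mCPBA (1.05 equiv), CH2Cl2, −20 → 0 °C; then 1 M HCl, THF, 0 °C; chromatography removes the minor cis isomer
Reagents that add atoms: 3-chloroperoxybenzoic acid, O=C(OO)c1cccc(Cl)c1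
Why: Rubottom oxidation, in which the peracid oxidises the most electron-rich (silyl enol ether) alkene from the face anti to the neighbouring isopropenyl group, so the new C1–O bond is trans (α) to the side chain.

Step 3
Reactants: 5 trans-6-hydroxycarvone
Product: 6 cis-6-(4-nitrobenzoyloxy)carvone (1β-ester)
Conditions: 4-O2NC6H4CO2H (4 equiv), PPh3 (4 equiv), DIAD (4 equiv), THF, 0 °C → rt
Reagents that add atoms: 4-nitrobenzoic acid, O=C(O)c1ccc(cc1)[N+](=O)[O-]
Why: Mitsunobu reaction (hindered-alcohol variant with the acidic 4-nitrobenzoic acid), in which SN2 displacement at the carbonyl-activated carbinol carbon inverts C1 from α to β, while anti E2 loss is geometrically impossible because the only β-hydrogen (H6) is cis to the leaving group.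

Step 4
Reactants: 6 cis-6-(4-nitrobenzoyloxy)carvone
Product: 7 2β-hydroxy-1β-(4-nitrobenzoyloxy)cyclohexene
Conditions: NaBH4 (1.1 equiv), CeCl3·7H2O (1.1 equiv), MeOH, −78 → −40 °C
Reagents that add atoms: none
Why: Luche 1,2-reduction, in which hydride adds axially from the α face (the sense of carvone → cis-carveol, reinforced by the axial 1β-acyloxy group blocking the β face) to set C2 as the 2β pseudo-equatorial alcohol, and any 1→2 acyl shift is harmless because step 5 removes the ester.

Step 5
Reactants: 7 2β-hydroxy-1β-(4-nitrobenzoyloxy)cyclohexene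
Product: 8 all-cis cyclohexenediol (1β,2β-diol)
Conditions: K2CO3 (0.2 equiv), MeOH, 0 °C → rt
Reagents that add atoms: none
Why: Base-catalysed transesterification (methanolysis) of the activated 4-nitrobenzoate cleaves only the acyl–oxygen bond, so no stereocentre is touched.

Step 6
Reactants: 8 all-cis cyclohexenediol
Product: 9 all-cis epoxy diol (3β,4β-epoxide)
Conditions: VO(acac)2 (3 mol %), t-BuOOH (5.5 M in decane, 1.15 equiv), CH2Cl2, 0 °C → rt
Reagents that add atoms: tert-butyl hydroperoxide, CC(C)(C)OO
Why: Hydroxyl-directed vanadium-catalysed epoxidation (Sharpless–Michaelson type), in which the allylic 2β-OH and the homoallylic axial 1β-OH both deliver the bound peroxide to the β face of the trisubstituted ring alkene, setting C3 and C4 syn to the diol, while the less nucleophilic 1,1-disubstituted isopropenyl group reacts far more slowly.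

Step 7
Reactants: 10 angelic acid
Product: 11 angelic 2,4,6-trichlorobenzoic mixed anhydride
Conditions: 2,4,6-Cl3C6H2COCl (1.0 equiv), Et3N (1.05 equiv), toluene, rt, 2 h; filter off the ammonium salt, concentrate
Reagents that add atoms: 2,4,6-trichlorobenzoyl chloride, O=C(Cl)c1c(Cl)cc(Cl)cc1Cl
Why: Yamaguchi mixed-anhydride formation activates the acid under mild base without any nucleophilic catalyst, so the Z alkene is not isomerised.

Step 8
Reactants: 9 all-cis epoxy diol; 11 angelic 2,4,6-trichlorobenzoic mixed anhydride (5 equiv)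
Product: 12 1β,2β-bis-angelate epoxide
Conditions: Et3N (6 equiv), toluene, 80 °C, 36 h
Reagents that add atoms: none
Why: Yamaguchi-type esterification run thermally without a pyridine catalyst, in which both alcohols attack the unhindered angeloyl carbonyl (the 2,6-dichloro-flanked aroyl carbonyl is blocked), the Z geometry is kept because no reversible conjugate addition to the acyl donor occurs, and the all-cis array prevents any oxygen from reaching the backside of C3 or C4.

Step 9
Reactants: 12 1β,2β-bis-angelate epoxide
Product: 13 C8 primary allylic alcohol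
Conditions: SeO2 (20 mol %), t-BuOOH (5.5 M in decane, 2.5 equiv), CH2Cl2, 0 °C → rt
Reagents that add atoms: tert-butyl hydroperoxide, CC(C)(C)OO
Why: SeO2 allylic oxidation (ene reaction then [2,3]-sigmatropic shift) of the only electron-rich alkene left attacks the CH3 rather than the hindered tertiary C6–H, the conjugated angelates are too electron-poor to compete, and any over-oxidised enal 14 converges in step 10.

Step 10
Reactants: 13 C8 primary allylic alcohol
Product: 14 2-substituted acrolein (C8 enal, fragment 1)
Conditions: Dess–Martin periodinane (1.3 equiv), pyridine (3 equiv), CH2Cl2, 0 °C → rt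
Reagents that add atoms: none
Why: Dess–Martin oxidation under buffered, non-basic conditions gives the enal without moving the C7=C14 alkene into the ring, eliminating the C1 ester or opening the epoxide.

Step 11
Reactants: 15 allylmagnesium bromide; 16 (−)-B-methoxydiisopinocampheylborane (from (+)-α-pinene)
Product: 17 B-allyldiisopinocampheylborane (fragment 2)
Conditions: Et2O, −78 °C → rt, 1 h; dilute with pentane, filter off the Mg salts under Ar, use the solution at once
Reagents that add atoms: none
Why: Transmetalation (displacement of methoxide on boron by the Grignard reagent) gives the salt-free chiral allylborane with the four pinane stereocentres of each ligand unchanged.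

Step 12
Reactants: 14 2-substituted acrolein; 17 B-allyldiisopinocampheylborane (1.5 equiv)
Product: 19 (8S)-homoallylic alcohol, via diisopinocampheylborinate ester 18 (not isolated)
Conditions: Et2O/pentane, −100 → −78 °C, 3 h; then NaBO3·4H2O, THF/H2O, rt
Reagents that add atoms: none
Why: Brown asymmetric allylboration (carbonyl allylation through a closed Zimmerman–Traxler chair), in which the (+)-α-pinene-derived reagent attacks the Si face of 2-substituted acroleins (same sense as benzaldehyde → (S)-1-phenylbut-3-en-1-ol), so reagent control forms the C8–C9 bond and sets C8 as S, and the near-neutral perborate work-up spares esters and epoxide.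

Step 13
Reactants: 19 (8S)-homoallylic alcohol
Product: 20 (8S)-acetate
Conditions: Ac2O (3 equiv), pyridine, DMAP (5 mol %), CH2Cl2, 0 °C → rt
Reagents that add atoms: acetic anhydride, CC(=O)OC(C)=O
Why: Nucleophile-catalysed O-acetylation of the only free hydroxyl proceeds with retention at C8, since the C–O bond is not broken.

Step 14
Reactants: 20 (8S)-acetate
Product: 21 target CNP0188566.2
Conditions: second-generation Grubbs catalyst (H2IMes)(PCy3)Cl2Ru=CHPh (5 mol %), 2-methylbut-2-ene/CH2Cl2 (1:1), 40 °C, sealed tube
Reagents that add atoms: 2-methylbut-2-ene, CC=C(C)C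
Why: Olefin cross-metathesis, in which only the monosubstituted terminal alkene engages the catalyst and excess 2-methylbut-2-ene caps it as the prenyl group, while the flanked 1,1-disubstituted C7=C14 alkene and the trisubstituted electron-poor angelates are spectators and no stereocentre is touched.

## Compound list
1 | (R)-(−)-carvone, (5R)-2-methyl-5-(prop-1-en-2-yl)cyclohex-2-en-1-one | C=C(C)[C@@H]1CC=C(C)C(=O)C1 | starting material
2 | lithium cross-conjugated dienolate of carvone | C=C(C)[C@@H]1CC=C(C)C([O-])=C1.[Li+] | intermediate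
3 | (R)-trimethyl{[6-methyl-3-(prop-1-en-2-yl)cyclohexa-1,5-dien-1-yl]oxy}silane | C=C(C)[C@@H]1CC=C(C)C(O[Si](C)(C)C)=C1 | intermediate
4 | trans-6-(trimethylsilyloxy)carvone (1α-OSiMe3) | C=C(C)[C@@H]1CC=C(C)C(=O)[C@H]1O[Si](C)(C)C | intermediate
5 | trans-6-hydroxycarvone, (5S,6S)-6-hydroxy-2-methyl-5-(prop-1-en-2-yl)cyclohex-2-en-1-one (OH anti to isopropenyl) | C=C(C)[C@@H]1CC=C(C)C(=O)[C@H]1O | intermediate
6 | (1R,6S)-3-methyl-2-oxo-6-(prop-1-en-2-yl)cyclohex-3-en-1-yl 4-nitrobenzoate (ester cis to isopropenyl) | C=C(C)[C@@H]1CC=C(C)C(=O)[C@@H]1OC(=O)c2ccc(cc2)[N+](=O)[O-] | intermediate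
7 | (1R,2S,6S)-2-hydroxy-3-methyl-6-(prop-1-en-2-yl)cyclohex-3-en-1-yl 4-nitrobenzoate (all-cis) | C=C(C)[C@@H]1CC=C(C)[C@H](O)[C@@H]1OC(=O)c2ccc(cc2)[N+](=O)[O-] | intermediate
8 | (1R,2S,6S)-3-methyl-6-(prop-1-en-2-yl)cyclohex-3-ene-1,2-diol (both OH cis to isopropenyl) | C=C(C)[C@@H]1CC=C(C)[C@H](O)[C@@H]1O | intermediate
9 | 3β,4β-epoxide of 8: 1-methyl-4-(prop-1-en-2-yl)-7-oxabicyclo[4.1.0]heptane-2,3-diol with epoxide O, both OH and isopropenyl on one face | C=C(C)[C@@H]1C[C@@H]2O[C@]2(C)[C@H](O)[C@@H]1O | intermediate
10 | angelic acid, (Z)-2-methylbut-2-enoic acid | OC(=O)/C(C)=C\C | starting material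
11 | (Z)-2-methylbut-2-enoic 2,4,6-trichlorobenzoic anhydride | O=C(OC(=O)/C(C)=C\C)c1c(Cl)cc(Cl)cc1Cl | intermediate
12 | 1β,2β-bis(angeloyloxy)-3β,4β-epoxide bearing isopropenyl at C6 | C=C(C)[C@@H]1C[C@@H]2O[C@]2(C)[C@H](OC(=O)/C(C)=C\C)[C@@H]1OC(=O)/C(C)=C\C | intermediate
13 | as 12 with C6 side chain C(=CH2)CH2OH | C=C(CO)[C@@H]1C[C@@H]2O[C@]2(C)[C@H](OC(=O)/C(C)=C\C)[C@@H]1OC(=O)/C(C)=C\C | intermediate
14 | as 12 with C6 side chain C(=CH2)CHO (2-substituted acrolein) | C=C(C=O)[C@@H]1C[C@@H]2O[C@]2(C)[C@H](OC(=O)/C(C)=C\C)[C@@H]1OC(=O)/C(C)=C\C | intermediate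
15 | allylmagnesium bromide | C=CC[Mg]Br | starting material
16 | (−)-B-methoxydiisopinocampheylborane, ligands from (+)-α-pinene | COB([C@@H]1C[C@@H]2C[C@H]([C@H]1C)C2(C)C)[C@@H]1C[C@@H]2C[C@H]([C@H]1C)C2(C)C | starting material
17 | B-allyldiisopinocampheylborane, ligands from (+)-α-pinene | C=CCB([C@@H]1C[C@@H]2C[C@H]([C@H]1C)C2(C)C)[C@@H]1C[C@@H]2C[C@H]([C@H]1C)C2(C)C | intermediate
18 | diisopinocampheylborinate ester of 19 | C=C([C@H](CC=C)OB([C@@H]3C[C@@H]4C[C@H]([C@H]3C)C4(C)C)[C@@H]3C[C@@H]4C[C@H]([C@H]3C)C4(C)C)[C@@H]1C[C@@H]2O[C@]2(C)[C@H](OC(=O)/C(C)=C\C)[C@@H]1OC(=O)/C(C)=C\C | intermediate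
19 | as 12 with C6 side chain C(=CH2)–(8S)-CH(OH)–CH2CH=CH2 | C=C([C@H](CC=C)O)[C@@H]1C[C@@H]2O[C@]2(C)[C@H](OC(=O)/C(C)=C\C)[C@@H]1OC(=O)/C(C)=C\C | intermediate
20 | 8-O-acetate of 19 | C=C([C@H](CC=C)OC(C)=O)[C@@H]1C[C@@H]2O[C@]2(C)[C@H](OC(=O)/C(C)=C\C)[C@@H]1OC(=O)/C(C)=C\C | intermediate
21 | (1R,2R,3S,4S,6S,8S)-8-acetoxy-1,2-bis(angeloyloxy)-3,4-epoxybisabola-7(14),10-diene | C=C([C@H](CC=C(C)C)OC(C)=O)[C@@H]1C[C@@H]2O[C@]2(C)[C@H](OC(=O)/C(C)=C\C)[C@@H]1OC(=O)/C(C)=C\C | target

## Step count
Total step count: 14. Twelve steps are on the main line. Two prepare partners: step 7 for the acyl donor and step 11 for the allylborane.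
Longest linear sequence: 12 steps from 1 to 21 (steps 1–6, 8–10, 12–14).

## Steps most likely to fail, with fallbacks

**Step 3 (Mitsunobu inversion of a hindered α-ketol).** The risks are slow substitution, partial retention or epimerisation. The fallback replaces substitution by an oxidation–reduction inversion. It sets out from 5 and comes back to the route at 8. Et3SiCl and imidazole convert 5 into trans-6-(triethylsilyloxy)carvone F1. Luche reduction (NaBH4, CeCl3·7H2O, MeOH) then gives the 2β-hydroxy-1α-triethylsilyloxy cyclohexene F2. TBSOTf and 2,6-lutidine give the 2β-TBS-1α-TES bis-silyl ether F3. PPTS in MeOH removes only the triethylsilyl group to give the 1α-alcohol 2β-TBS ether F4, and buffered Dess–Martin oxidation gives the C1 ketone F5. LiBH(s-Bu)3 in THF at −78 °C delivers hydride from the equatorial α side, the sense known for isopulegone → neoisopulegol, and this gives the axial 1β-alcohol 2β-TBS ether F6. Bu4NF then releases 8.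

**Step 8 (double angeloylation, the second one on an axial flanked alcohol).** The risks are an incomplete second acylation or Z→E drift to tiglate. The fallback builds the Z alkene on the ester instead of transferring it. It sets out from 9 and comes back at 12. 2-[Bis(2,2,2-trifluoroethoxy)phosphoryl]propanoic acid, DCC and DMAP form a very reactive, non-isomerisable acyl donor and acylate both hydroxyls to give the bis(phosphonopropionate) F7. A double Still–Gennari olefination (KN(SiMe3)2, 18-crown-6, THF, −78 °C, then acetaldehyde) then gives the two Z-configured angelates of 12.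

**Step 9 (SeO2 allylic oxidation of a polyfunctional substrate).** The risks are low conversion or acid damage to the epoxide. The fallback uses an ene-type chlorination followed by an N-oxide oxidation. It sets out from 12 and comes back at 14, bypassing 13. Ca(OCl)2 with solid CO2 in CH2Cl2/H2O at 0 °C chlorinates only the electron-rich isopropenyl group to give the C8 allylic chloride F8. N-methylmorpholine N-oxide with NaI (10 mol %) in MeCN displaces the halide and fragments to the enal 14.

## Further compounds
F1 | step 3 | trans-6-(triethylsilyloxy)carvone | C=C(C)[C@@H]1CC=C(C)C(=O)[C@H]1O[Si](CC)(CC)CC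
F2 | step 3 | 2β-hydroxy-1α-triethylsilyloxy cyclohexene | C=C(C)[C@@H]1CC=C(C)[C@H](O)[C@H]1O[Si](CC)(CC)CC
F3 | step 3 | 2β-TBS-1α-TES bis-silyl ether | C=C(C)[C@@H]1CC=C(C)[C@H](O[Si](C)(C)C(C)(C)C)[C@H]1O[Si](CC)(CC)CC
F4 | step 3 | 1α-alcohol 2β-TBS ether | C=C(C)[C@@H]1CC=C(C)[C@H](O[Si](C)(C)C(C)(C)C)[C@H]1O
F5 | step 3 | C1 ketone | C=C(C)[C@@H]1CC=C(C)[C@H](O[Si](C)(C)C(C)(C)C)C1=O
F6 | step 3 | axial 1β-alcohol 2β-TBS ether | C=C(C)[C@@H]1CC=C(C)[C@H](O[Si](C)(C)C(C)(C)C)[C@@H]1O
F7 | step 8 | bis(phosphonopropionate) of 9 (mixture of epimers at the two P-bearing carbons) | C=C(C)[C@@H]1C[C@@H]2O[C@]2(C)[C@H](OC(=O)C(C)P(=O)(OCC(F)(F)F)OCC(F)(F)F)[C@@H]1OC(=O)C(C)P(=O)(OCC(F)(F)F)OCC(F)(F)F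
F8 | step 9 | C8 allylic chloride | C=C(CCl)[C@@H]1C[C@@H]2O[C@]2(C)[C@H](OC(=O)/C(C)=C\C)[C@@H]1OC(=O)/C(C)=C\C
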